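**Plan**

1. Numbering (octahydronaphthalen-1(2H)-one): C1 ketone, C2 (CH3, OH), C3 (sec-butyl), C4 (CH3, acyl), C4a (H), C5 (CH3), C6, C7 (CH3, OH), C8, C8a (OH); ring A = C4a, C5, C6, C7, C8, C8a; ring B = C1, C2, C3, C4, C4a, C8a.
2. Enabling feature: ring A is a 5-methylcyclohexane-1,3-diol. Its two tertiary carbinol carbons C7 and C8a flank the single CH2 C8 (a latent 1,3-diketone), and C4a–C5(CH3)–C6 is a latent isobutenyl group, a 2-methylallyl unit that can add twice to carbonyl groups with transfer of its methyl hydrogens.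
3. Retrosynthesis: first the enol ether and C5–H (formylation/O-methylation; hydrogenation of a C5 methylidene), then C4a–C8a and C6–C7 together (double carbonyl-ene cascade of an acyclic isobutenyl 1,2,4-triketone), then C1–C2 (acetylide plus methyl ketone) and C3–C4 (Ireland–Claisen).
4. Forward: C3–C4 by Claisen, C1–C2 by acetylide addition, alkenes and alkyne raised to the tetraketone level, then ring B (C4a–C8a) and ring A (C6–C7) close in that order in one flask; the side chain is finished last.
5. Stereochemistry: sec-butyl centre from (S)-3-methylpentanoic acid; C3 and C4 by chirality transfer from (S)-but-3-yn-2-ol through the Claisen chair; C2 by 1,2-induction from C3; C4a, C8a and C7 in the cascade (chair, then aluminium chelate); C5 by hydroxyl-directed hydrogenation.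
6. Helpers: Et3Si on the C2 oxygen (prevents a hemiketal with the C7 ketone) and two chlorines on C8 (stop enolisation of the 1,3-diketone and activate both ketones); both are removed after the cascade.

Key step: step 13

Assumption: 1, 7 and 13 are available as single enantiomers; locants such as C4a or C8a in the Why lines refer to the target numbering given in the plan.

**Route**

Step 1
Reactants: 1 (S)-but-3-yn-2-ol; 2 2-bromopropene
Product: 3 (S)-5-methylhex-5-en-3-yn-2-ol
Conditions: Pd(PPh3)2Cl2 (2 mol%), CuI (4 mol%), Et3N, THF, 40 °C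
Reagents that add atoms: none
Why: Sonogashira coupling of a terminal alkyne with a vinyl bromide should give the enyne without touching the carbinol stereocentre.

Step 2
Reactants: 3 (S)-5-methylhex-5-en-3-yn-2-ol
Product: 5 (2S,3Z)-4-iodo-5-methylhexa-3,5-dien-2-ol, via cyclic alkenylalanate 4 (not isolated)
Conditions: NaAlH2(OCH2CH2OMe)2, THF, 0 °C to rt; then I2, −78 to 0 °C
Reagents that add atoms: iodine, II
Why: Alkoxide-directed trans-hydroalumination of the propargylic alcohol puts aluminium on the distal alkyne carbon cis to the carbinol carbon, and iodinolysis with retention should give the (Z)-iodoalkene.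

Step 3
Reactants: 5 (2S,3Z)-4-iodo-5-methylhexa-3,5-dien-2-ol
Product: 6 (2S,3E)-4,5-dimethylhexa-3,5-dien-2-ol
Conditions: MeZnCl (3 equiv), Pd(PPh3)4 (5 mol%), THF, 50 °C
Reagents that add atoms: methylzinc chloride, C[Zn]Cl
Why: Negishi coupling proceeds with retention of alkene geometry, so the new methyl group is cis to the carbinol carbon as the Claisen step requires.

Step 4
Reactants: 6 (2S,3E)-4,5-dimethylhexa-3,5-dien-2-ol; 7 (S)-3-methylpentanoic acid
Product: 8 (2S,3E)-4,5-dimethylhexa-3,5-dien-2-yl (3S)-3-methylpentanoate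
Conditions: DCC, DMAP (cat.), CH2Cl2, 0 °C to rt
Reagents that add atoms: none
Why: Steglich esterification acylates the secondary allylic alcohol under neutral conditions without allylic transposition.

Step 5
Reactants: 8 (2S,3E)-4,5-dimethylhexa-3,5-dien-2-yl (3S)-3-methylpentanoate
Product: 11 (2R,3R,4E)-2-[(2S)-butan-2-yl]-3-methyl-3-(prop-1-en-2-yl)hex-4-enoic acid, via silyl ketene acetal 9 (not isolated), via trimethylsilyl ester 10 (not isolated)
Conditions: LiN(iPr)2, THF, −78 °C; Me3SiCl, Et3N; −78 to 60 °C; then 1 M HCl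
Reagents that add atoms: none
Why: Ireland–Claisen rearrangement: enolisation in THF gives the (E)-silyl ketene acetal, which should rearrange through a chair with the carbinol methyl equatorial, transferring the (S)-carbinol configuration to the quaternary (future C4) and tertiary (future C3) centres and leaving an (E)-propenyl group.

Step 6
Reactants: 11 (2R,3R,4E)-2-[(2S)-butan-2-yl]-3-methyl-3-(prop-1-en-2-yl)hex-4-enoic acid
Product: 12 (3R,4R,5E)-3-[(2S)-butan-2-yl]-4-methyl-4-(prop-1-en-2-yl)hept-5-en-2-one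
Conditions: MeLi (3 equiv), Et2O, 0 °C to rt; then H2O
Reagents that add atoms: methyllithium, [Li]C
Why: Addition of methyllithium to the lithium carboxylate stops at the dilithium gem-diolate, so the methyl ketone appears only on work-up and its α-centre is not exposed to base.

Step 7
Reactants: 12 (3R,4R,5E)-3-[(2S)-butan-2-yl]-4-methyl-4-(prop-1-en-2-yl)hept-5-en-2-one; 13 (S)-pent-4-yn-2-ol
Product: 15 (2E,4R,5R,6S,10S)-5-[(2S)-butan-2-yl]-4,6-dimethyl-4-(prop-1-en-2-yl)-6,10-bis(triethylsilyloxy)undec-2-en-7-yne, via dialkoxide 14 (not isolated)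
Conditions: 13, n-BuLi (2 equiv), THF, −78 °C; CeCl3; 12, −78 to −30 °C; then Et3SiOTf (2.6 equiv), −30 to 0 °C
Reagents that add atoms: triethylsilyl trifluoromethanesulfonate, CC[Si](CC)(CC)OS(=O)(=O)C(F)(F)F
Why: The cerium acetylide should add to the hindered ketone without enolising it and, by 1,2-induction, anti to the quaternary carbon and past the α-hydrogen, which sets the future C2 centre; both alkoxides are silylated in the same flask.

Step 8
Reactants: 15 (2E,4R,5R,6S,10S)-5-[(2S)-butan-2-yl]-4,6-dimethyl-4-(prop-1-en-2-yl)-6,10-bis(triethylsilyloxy)undec-2-en-7-yne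
Product: 16 (2S,3R,4S,8S)-2-acetyl-3-[(2S)-butan-2-yl]-2,4-dimethyl-4,8-bis(triethylsilyloxy)non-5-ynal
Conditions: O3, CH2Cl2, −78 °C (stopped when 15 is consumed); then PPh3, −78 °C to rt
Reagents that add atoms: ozone, [O-][O+]=O
Why: Ozonolysis with reductive work-up cleaves the isopropenyl group to the methyl ketone and the propenyl group to the aldehyde, the two alkenes reacting far faster with ozone than the hindered internal alkyne.

Step 9
Reactants: 16 (2S,3R,4S,8S)-2-acetyl-3-[(2S)-butan-2-yl]-2,4-dimethyl-4,8-bis(triethylsilyloxy)non-5-ynal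
Product: 17 (3R,4R,5S,9S)-4-[(2S)-butan-2-yl]-3,5-dimethyl-3-(2-methylprop-1-en-1-yl)-5,9-bis(triethylsilyloxy)dec-6-yn-2-one
Conditions: iPrPPh3I, KN(SiMe3)2, THF, 0 °C; then 16, −78 to 0 °C
Reagents that add atoms: isopropyltriphenylphosphonium iodide, CC(C)[P+](c1ccccc1)(c1ccccc1)c1ccccc1.[I-]
Why: Wittig olefination with the non-stabilised isopropylidene ylide should take the aldehyde in preference to the neopentylic methyl ketone and install the isobutenyl group.

Step 10
Reactants: 17 (3R,4R,5S,9S)-4-[(2S)-butan-2-yl]-3,5-dimethyl-3-(2-methylprop-1-en-1-yl)-5,9-bis(triethylsilyloxy)dec-6-yn-2-one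
Product: 19 acyloin (7-hydroxy-2,6-dione corresponding to 17), via bis(boronate) 18 (not isolated)
Conditions: B2pin2, Pt(PPh3)4 (5 mol%), DMF, 80 °C; then NaBO3·4H2O, THF/H2O, rt
Reagents that add atoms: sodium perborate, [Na+].[O-]OB=O
Why: Platinum-catalysed cis-diboration is specific for the alkyne (alkene and ketone untouched) and oxidation of both C–B bonds gives the enediol, which tautomerises to the acyloin (its regioisomer and carbinol epimers converge in step 11).

Step 11
Reactants: 19 acyloin
Product: 21 (3R,4R,5S)-4-[(2S)-butan-2-yl]-3,5-dimethyl-3-(2-methylprop-1-en-1-yl)-5-(triethylsilyloxy)decane-2,6,7,9-tetrone, via acyloin diol 20 (not isolated)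
Conditions: PPTS, MeOH, 0 °C; solvent removed; Dess–Martin periodinane, NaHCO3, CH2Cl2, rt
Reagents that add atoms: none
Why: Mild acid methanolysis should remove only the secondary silyl ether, and Dess–Martin oxidation then converts the acyloin hydroxyl and the secondary carbinol into ketones without touching the alkene or the tertiary silyl ether.

Step 12
Reactants: 21 (3R,4R,5S)-4-[(2S)-butan-2-yl]-3,5-dimethyl-3-(2-methylprop-1-en-1-yl)-5-(triethylsilyloxy)decane-2,6,7,9-tetrone
Product: 22 (3R,4R,5S)-4-[(2S)-butan-2-yl]-8,8-dichloro-3,5-dimethyl-3-(2-methylprop-1-en-1-yl)-5-(triethylsilyloxy)decane-2,6,7,9-tetrone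
Conditions: NCS (2.2 equiv), CH2Cl2, 0 °C to rt
Reagents that add atoms: N-chlorosuccinimide, O=C1CCC(=O)N1Cl
Why: The enolised 1,3-dicarbonyl unit should be chlorinated twice at its central carbon (α,α-dichlorination of a 1,3-diketone), the acid-free conditions leaving the trisubstituted alkene alone.

Step 13
Reactants: 22 (3R,4R,5S)-4-[(2S)-butan-2-yl]-8,8-dichloro-3,5-dimethyl-3-(2-methylprop-1-en-1-yl)-5-(triethylsilyloxy)decane-2,6,7,9-tetrone
Product: 24 (2S,3R,4S,4aR,7R,8aR)-4-acetyl-3-[(2S)-butan-2-yl]-8,8-dichloro-7,8a-dihydroxy-2,4,7-trimethyl-5-methylidene-2-(triethylsilyloxy)octahydronaphthalen-1(2H)-one, via monocyclic ene adduct 23 (not isolated)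
Conditions: Me2AlCl (3 equiv), CH2Cl2, −78 to 0 °C; aq. NaHCO3
Reagents that add atoms: none
Why: Proposed new method: Me2AlCl should bind the future C8a carbonyl, which cannot enolise and is made the most electrophilic by the neighbouring C1 carbonyl and the CCl2 group, and the isobutenyl alkene should add to it through C4a with transfer of a hydrogen from one of its methyl groups to oxygen (a carbonyl-ene reaction of the citronellal to isopulegol kind) to give the aluminium alkoxide of 23 with a new isopropenyl group; this alkoxide then holds the dichloro-activated methyl ketone (future C7) in a six-membered chelate and the 1,1-disubstituted alkene adds through its CH2 terminus (C6) with hydrogen transfer from its methyl group, which leaves the C5 methylidene. The closest known reactions are the Lewis-acid-promoted intramolecular carbonyl-ene cyclisations of 1,2-dicarbonyl compounds onto trisubstituted alkenes and of ketones onto 1,1-disubstituted alkenes; running both in one flask on a chlorine-blocked 1,2,4-triketone is the untested part. Ring B closes through a six-membered chair with C4a inside and the second alkene carbon outside the new ring (6-exo-trig at the alkene), and ring A closes with both alkene carbons inside the ring (6-endo-trig at the alkene) to give a methylidenecyclohexanol. C4a and C8a are set by that chair, in which the isobutenyl group is equatorial and the reacting carbonyl oxygen axial (opposed to the C1 carbonyl dipole), the chair itself being dictated by the C2, C3 and C4 centres (C4 methyl, C3 sec-butyl and C2 silyloxy axial, which avoids the syn-axial acetyl/methyl pair of the alternative chair); C7 is set by the aluminium bridge from the C8a oxygen, which forces the C7 oxygen axial and cis to it. The step needs site selectivity among four ketones and freedom from enolisation: attack on the C1 carbonyl would give a five-membered ring at a carbon flanked by two fully substituted centres, the C7 ketone can close only a six-membered ring and only after the first event, the unactivated neopentylic acetyl group is the poorest enophile, and the CCl2 group both removes the acidic CH2 of the 1,3-diketone and activates the two ketones it separates.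

Step 14
Reactants: 24 (2S,3R,4S,4aR,7R,8aR)-4-acetyl-3-[(2S)-butan-2-yl]-8,8-dichloro-7,8a-dihydroxy-2,4,7-trimethyl-5-methylidene-2-(triethylsilyloxy)octahydronaphthalen-1(2H)-one
Product: 25 (2S,3R,4R,4aR,5R,7R,8aR)-4-acetyl-3-[(2S)-butan-2-yl]-8,8-dichloro-7,8a-dihydroxy-2,4,5,7-tetramethyl-2-(triethylsilyloxy)octahydronaphthalen-1(2H)-one
Conditions: H2 (1 atm), [Ir(cod)(PCy3)(py)]PF6 (5 mol%), CH2Cl2, rt
Reagents that add atoms: none
Why: Hydroxyl-directed hydrogenation: the cationic iridium catalyst is bound by the axial C7 and C8a hydroxyl groups on the α face and should deliver hydrogen to C5 from that face, which makes the C5 methyl equatorial (β).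

Step 15
Reactants: 25 (2S,3R,4R,4aR,5R,7R,8aR)-4-acetyl-3-[(2S)-butan-2-yl]-8,8-dichloro-7,8a-dihydroxy-2,4,5,7-tetramethyl-2-(triethylsilyloxy)octahydronaphthalen-1(2H)-one
Product: 26 (2S,3R,4R,4aR,5R,7R,8aR)-4-acetyl-3-[(2S)-butan-2-yl]-7,8a-dihydroxy-2,4,5,7-tetramethyl-2-(triethylsilyloxy)octahydronaphthalen-1(2H)-one
Conditions: Bu3SnH (5 equiv, 1 M), AIBN (cat.), benzene, 80 °C
Reagents that add atoms: none
Why: Radical hydrodechlorination with tin hydride should remove both chlorines from C8 in turn, the high tin hydride concentration being chosen so that hydrogen transfer outruns a 1,2-acyl shift of the C8 radical.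

Step 16
Reactants: 26 (2S,3R,4R,4aR,5R,7R,8aR)-4-acetyl-3-[(2S)-butan-2-yl]-7,8a-dihydroxy-2,4,5,7-tetramethyl-2-(triethylsilyloxy)octahydronaphthalen-1(2H)-one
Product: 27 (2S,3R,4R,4aR,5R,7R,8aR)-3-[(2S)-butan-2-yl]-7,8a-dihydroxy-2,4,5,7-tetramethyl-4-(3-oxopropanoyl)-2-(triethylsilyloxy)octahydronaphthalen-1(2H)-one
Conditions: LiN(SiMe3)2 (3.5 equiv), THF, −78 °C; HCO2CH2CF3, −78 to −20 °C; 1 M HCl work-up
Reagents that add atoms: 2,2,2-trifluoroethyl formate, O=COCC(F)(F)F
Why: Claisen formylation should occur at the acetyl methyl group, the only enolisable position (the ring ketone has no α-hydrogen), to give the β-keto aldehyde.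

Step 17
Reactants: 27 (2S,3R,4R,4aR,5R,7R,8aR)-3-[(2S)-butan-2-yl]-7,8a-dihydroxy-2,4,5,7-tetramethyl-4-(3-oxopropanoyl)-2-(triethylsilyloxy)octahydronaphthalen-1(2H)-one
Product: 28 (2S,3R,4S,4aR,5R,7R,8aR)-3-[(2S)-butan-2-yl]-2,7,8a-trihydroxy-4-[(2E)-3-methoxyprop-2-enoyl]-2,4,5,7-tetramethyloctahydronaphthalen-1(2H)-one (target)
Conditions: TsOH·H2O (cat.), MeOH, rt
Reagents that add atoms: methanol, CO
Why: Acid-catalysed enol etherification of the β-keto aldehyde at the aldehyde carbon (hemiacetal, loss of water) should give the thermodynamically preferred (E)-β-methoxy enone, and the same acid cleaves the tertiary triethylsilyl ether.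

**Compound list**

1 | (S)-but-3-yn-2-ol | C[C@H](O)C#C | starting material
2 | 2-bromopropene | CC(Br)=C | starting material
3 | (S)-5-methylhex-5-en-3-yn-2-ol | C[C@H](O)C#CC(C)=C | intermediate
4 | sodium cyclic alkenylalanate from 3 (five-membered C–O–Al–C=C ring, aluminium on the carbon bearing the isopropenyl group; not isolated) | C[C@@H]1O[Al-](OCCOC)(OCCOC)C(C(C)=C)=C1.[Na+] | intermediate
5 | (2S,3Z)-4-iodo-5-methylhexa-3,5-dien-2-ol | C[C@H](O)/C=C(\I)C(C)=C | intermediate
6 | (2S,3E)-4,5-dimethylhexa-3,5-dien-2-ol | C[C@H](O)/C=C(\C)C(C)=C | intermediate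
7 | (S)-3-methylpentanoic acid | CC[C@H](C)CC(O)=O | starting material
8 | (2S,3E)-4,5-dimethylhexa-3,5-dien-2-yl (3S)-3-methylpentanoate | CC[C@H](C)CC(=O)O[C@@H](C)/C=C(\C)C(C)=C | intermediate
9 | (E)-O-trimethylsilyl ketene acetal of 8 (not isolated) | CC[C@H](C)/C=C(/O[Si](C)(C)C)O[C@@H](C)/C=C(\C)C(C)=C | intermediate
10 | trimethylsilyl ester of 11 (not isolated) | CC[C@H](C)[C@@H](C(=O)O[Si](C)(C)C)[C@](C)(C(C)=C)/C=C/C | intermediate
11 | (2R,3R,4E)-2-[(2S)-butan-2-yl]-3-methyl-3-(prop-1-en-2-yl)hex-4-enoic acid | CC[C@H](C)[C@@H](C(O)=O)[C@](C)(C(C)=C)/C=C/C | intermediate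
12 | (3R,4R,5E)-3-[(2S)-butan-2-yl]-4-methyl-4-(prop-1-en-2-yl)hept-5-en-2-one | CC[C@H](C)[C@@H](C(C)=O)[C@](C)(C(C)=C)/C=C/C | intermediate
13 | (S)-pent-4-yn-2-ol | C#CC[C@H](C)O | starting material
14 | dialkoxide of the adduct of 12 and 13, written as the dilithium salt (not isolated) | CC[C@H](C)[C@@H]([C@](C)([O-])C#CC[C@H](C)[O-])[C@](C)(C(C)=C)/C=C/C.[Li+].[Li+] | intermediate
15 | (2E,4R,5R,6S,10S)-5-[(2S)-butan-2-yl]-4,6-dimethyl-4-(prop-1-en-2-yl)-6,10-bis(triethylsilyloxy)undec-2-en-7-yne | CC[C@H](C)[C@@H]([C@](C)(O[Si](CC)(CC)CC)C#CC[C@H](C)O[Si](CC)(CC)CC)[C@](C)(C(C)=C)/C=C/C | intermediate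
16 | (2S,3R,4S,8S)-2-acetyl-3-[(2S)-butan-2-yl]-2,4-dimethyl-4,8-bis(triethylsilyloxy)non-5-ynal | CC[C@H](C)[C@@H]([C@](C)(O[Si](CC)(CC)CC)C#CC[C@H](C)O[Si](CC)(CC)CC)[C@](C)(C(C)=O)C=O | intermediate
17 | (3R,4R,5S,9S)-4-[(2S)-butan-2-yl]-3,5-dimethyl-3-(2-methylprop-1-en-1-yl)-5,9-bis(triethylsilyloxy)dec-6-yn-2-one | CC[C@H](C)[C@@H]([C@](C)(O[Si](CC)(CC)CC)C#CC[C@H](C)O[Si](CC)(CC)CC)[C@](C)(C(C)=O)C=C(C)C | intermediate
18 | (6Z)-6,7-bis(pinacolboryl)dec-6-en-2-one corresponding to 17 (cis-diboration product; not isolated) | CC[C@H](C)[C@@H]([C@](C)(O[Si](CC)(CC)CC)/C(B1OC(C)(C)C(C)(C)O1)=C(/B1OC(C)(C)C(C)(C)O1)C[C@H](C)O[Si](CC)(CC)CC)[C@](C)(C(C)=O)C=C(C)C | intermediate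
19 | acyloin: 7-hydroxy-2,6-dione corresponding to 17, both silyl ethers kept, C7 carbinol as an epimer mixture | CC[C@H](C)[C@@H]([C@](C)(O[Si](CC)(CC)CC)C(=O)C(O)C[C@H](C)O[Si](CC)(CC)CC)[C@](C)(C(C)=O)C=C(C)C | intermediate
20 | acyloin diol: 19 without the secondary triethylsilyl group (not isolated) | CC[C@H](C)[C@@H]([C@](C)(O[Si](CC)(CC)CC)C(=O)C(O)C[C@H](C)O)[C@](C)(C(C)=O)C=C(C)C | intermediate
21 | (3R,4R,5S)-4-[(2S)-butan-2-yl]-3,5-dimethyl-3-(2-methylprop-1-en-1-yl)-5-(triethylsilyloxy)decane-2,6,7,9-tetrone (drawn as tetraketone; enolised between C7 and C9) | CC[C@H](C)[C@@H]([C@](C)(O[Si](CC)(CC)CC)C(=O)C(=O)CC(C)=O)[C@](C)(C(C)=O)C=C(C)C | intermediate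
22 | (3R,4R,5S)-4-[(2S)-butan-2-yl]-8,8-dichloro-3,5-dimethyl-3-(2-methylprop-1-en-1-yl)-5-(triethylsilyloxy)decane-2,6,7,9-tetrone | CC[C@H](C)[C@@H]([C@](C)(O[Si](CC)(CC)CC)C(=O)C(=O)C(Cl)(Cl)C(C)=O)[C@](C)(C(C)=O)C=C(C)C | intermediate
23 | monocyclic ene adduct: cyclohexanone (ring B) with C8a hydroxyl and 1,1-dichloro-2-oxopropyl group, C4a isopropenyl group, other centres as in 24; present as its aluminium alkoxide, written as the alcohol (not isolated) | CC[C@H](C)[C@@H]1[C@](C)(C(C)=O)[C@@H](C(C)=C)[C@](O)(C(Cl)(Cl)C(C)=O)C(=O)[C@@]1(C)O[Si](CC)(CC)CC | intermediate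
24 | (2S,3R,4S,4aR,7R,8aR)-4-acetyl-3-[(2S)-butan-2-yl]-8,8-dichloro-7,8a-dihydroxy-2,4,7-trimethyl-5-methylidene-2-(triethylsilyloxy)octahydronaphthalen-1(2H)-one | CC[C@H](C)[C@@H]1[C@](C)(C(C)=O)[C@H]2C(=C)C[C@@](C)(O)C(Cl)(Cl)[C@]2(O)C(=O)[C@@]1(C)O[Si](CC)(CC)CC | intermediate
25 | (2S,3R,4R,4aR,5R,7R,8aR)-4-acetyl-3-[(2S)-butan-2-yl]-8,8-dichloro-7,8a-dihydroxy-2,4,5,7-tetramethyl-2-(triethylsilyloxy)octahydronaphthalen-1(2H)-one | CC[C@H](C)[C@@H]1[C@](C)(C(C)=O)[C@H]2[C@H](C)C[C@@](C)(O)C(Cl)(Cl)[C@]2(O)C(=O)[C@@]1(C)O[Si](CC)(CC)CC | intermediate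
26 | (2S,3R,4R,4aR,5R,7R,8aR)-4-acetyl-3-[(2S)-butan-2-yl]-7,8a-dihydroxy-2,4,5,7-tetramethyl-2-(triethylsilyloxy)octahydronaphthalen-1(2H)-one | CC[C@H](C)[C@@H]1[C@](C)(C(C)=O)[C@H]2[C@H](C)C[C@@](C)(O)C[C@]2(O)C(=O)[C@@]1(C)O[Si](CC)(CC)CC | intermediate
27 | (2S,3R,4R,4aR,5R,7R,8aR)-3-[(2S)-butan-2-yl]-7,8a-dihydroxy-2,4,5,7-tetramethyl-4-(3-oxopropanoyl)-2-(triethylsilyloxy)octahydronaphthalen-1(2H)-one (drawn as keto aldehyde; enolised) | CC[C@H](C)[C@@H]1[C@](C)(C(=O)CC=O)[C@H]2[C@H](C)C[C@@](C)(O)C[C@]2(O)C(=O)[C@@]1(C)O[Si](CC)(CC)CC | intermediate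
28 | (2S,3R,4S,4aR,5R,7R,8aR)-3-[(2S)-butan-2-yl]-2,7,8a-trihydroxy-4-[(2E)-3-methoxyprop-2-enoyl]-2,4,5,7-tetramethyloctahydronaphthalen-1(2H)-one | CC[C@H](C)[C@@H]1[C@](C)(C(=O)/C=C/OC)[C@H]2[C@H](C)C[C@@](C)(O)C[C@]2(O)C(=O)[C@@]1(C)O | target

**Step count and risks**

Total step count: 17. Longest linear sequence: 17 steps (1 to 28); 2, 7 and 13 enter as bought building blocks.

Steps most likely to fail:

First, step 13 (the proposed cascade). The first ene reaction may be slowed by the congestion around C8a, so that methyl transfer from aluminium to the activated ketone, closure onto the C1 carbonyl (five-membered ring) or a chair of opposite folding (wrong C4a/C8a pair) compete; the cascade may also stop at 23. The fallback uses known reactions only and no chlorine helper, and it sets out from acyloin 19. Dess–Martin oxidation of 19 gives the 1,2-diketone F1, in which C7 is still a silyl ether so that no enolisable 1,3-dicarbonyl unit exists. Me2AlCl-promoted carbonyl-ene cyclisation of the 1,2-diketone onto the isobutenyl group gives the isopropenyl cyclohexanol F2. PPTS in MeOH frees the secondary alcohol to give the diol F3, and Dess–Martin oxidation gives the hydroxy diketone F4. A second, separate Me2AlCl-promoted carbonyl-ene cyclisation of the methyl ketone onto the 1,1-disubstituted alkene gives the methylidene decalin F5, and hydroxyl-directed hydrogenation as in step 14 brings the sequence back to 26.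

Second, step 7. The facial selectivity of the addition to the hindered ketone may be weak or opposite to the predicted one. The fallback sets out from acid 11, which is converted (EDC, MeNHOMe·HCl) into the N-methoxy-N-methylamide F6. The lithium acetylide of the silyl ether F7 (from 13 with Et3SiCl and imidazole) acylates to the ynone F8. MeMgBr with CeCl3 then adds the methyl group; methyl is now the incoming and the alkynyl group the resident substituent, so the same intrinsic facial bias gives the opposite configuration at C2, in the tertiary alcohol F9. Silylation with Et3SiOTf returns to 15.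

Third, step 9. The ylide may attack the acetyl group, or the formyl group may be lost by retro-Claisen cleavage of the non-enolisable keto aldehyde. The fallback sets out from 15. Ozonolysis with NaBH4 work-up gives the diol F10 (secondary carbinol as an epimer mixture), and TEMPO with PhI(OAc)2 oxidises only the primary alcohol to the hydroxy aldehyde F11. Wittig olefination with the same ylide, now in the absence of any ketone, gives the alkenyl carbinol F12, and Dess–Martin oxidation returns to 17.

Further compounds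
F1 | step 13 | 1,2-diketone from 19 with the C7 oxygen still as triethylsilyl ether | CC[C@H](C)[C@@H]([C@](C)(O[Si](CC)(CC)CC)C(=O)C(=O)C[C@H](C)O[Si](CC)(CC)CC)[C@](C)(C(C)=O)C=C(C)C
F2 | step 13 | isopropenyl cyclohexanol (ring B closed, side chain 2-(triethylsilyloxy)propyl on C8a) | CC[C@H](C)[C@@H]1[C@](C)(C(C)=O)[C@@H](C(C)=C)[C@](O)(C[C@H](C)O[Si](CC)(CC)CC)C(=O)[C@@]1(C)O[Si](CC)(CC)CC
F3 | step 13 | diol from F2 (secondary silyl ether removed) | CC[C@H](C)[C@@H]1[C@](C)(C(C)=O)[C@@H](C(C)=C)[C@](O)(C[C@H](C)O)C(=O)[C@@]1(C)O[Si](CC)(CC)CC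
F4 | step 13 | hydroxy diketone from F3 (2-oxopropyl group on C8a) | CC[C@H](C)[C@@H]1[C@](C)(C(C)=O)[C@@H](C(C)=C)[C@](O)(CC(C)=O)C(=O)[C@@]1(C)O[Si](CC)(CC)CC
F5 | step 13 | methylidene decalin (24 without the two chlorines) | CC[C@H](C)[C@@H]1[C@](C)(C(C)=O)[C@H]2C(=C)C[C@@](C)(O)C[C@]2(O)C(=O)[C@@]1(C)O[Si](CC)(CC)CC
F6 | step 7 | N-methoxy-N-methylamide of 11 | CC[C@H](C)[C@@H](C(=O)N(C)OC)[C@](C)(C(C)=C)/C=C/C
F7 | step 7 | (S)-triethyl(pent-4-yn-2-yloxy)silane | C#CC[C@H](C)O[Si](CC)(CC)CC
F8 | step 7 | ynone from F6 and the acetylide of F7 | CC[C@H](C)[C@@H](C(=O)C#CC[C@H](C)O[Si](CC)(CC)CC)[C@](C)(C(C)=C)/C=C/C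
F9 | step 7 | tertiary propargylic alcohol (15 without the tertiary silyl group) | CC[C@H](C)[C@@H]([C@](C)(O)C#CC[C@H](C)O[Si](CC)(CC)CC)[C@](C)(C(C)=C)/C=C/C
F10 | step 9 | diol from ozonolysis of 15 with NaBH4 work-up (hydroxymethyl and 1-hydroxyethyl on the quaternary carbon) | CC[C@H](C)[C@@H]([C@](C)(O[Si](CC)(CC)CC)C#CC[C@H](C)O[Si](CC)(CC)CC)[C@](C)(C(C)O)CO
F11 | step 9 | hydroxy aldehyde from F10 | CC[C@H](C)[C@@H]([C@](C)(O[Si](CC)(CC)CC)C#CC[C@H](C)O[Si](CC)(CC)CC)[C@](C)(C(C)O)C=O
F12 | step 9 | alkenyl carbinol from F11 (isobutenyl and 1-hydroxyethyl on the quaternary carbon) | CC[C@H](C)[C@@H]([C@](C)(O[Si](CC)(CC)CC)C#CC[C@H](C)O[Si](CC)(CC)CC)[C@](C)(C(C)O)C=C(C)C
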